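Compound numbers are those of the steps and of the compound list. Atoms are numbered as in eremophilanes (ring A: C1, C2, C3, C4, C5, C10; ring B: C5, C6, C7, C8, C9, C10).

## Analysis of the target

The target is an eremophilane-type bicycle of two fused six-membered carbocycles, esterified at the C3 oxygen with (2E,4E,6S)-6-methylocta-2,4-dienoic acid. Ring B holds the C8 ketone, which is conjugated linearly through C9=C10 and C1=C2 into ring A and cross-conjugated with the C7 isopropylidene group. The core has three contiguous stereocentres: C3 (acyloxy, 3S), C4 (secondary methyl, 4R) and the quaternary C5 (angular methyl, 5R). All three substituents lie on one face of ring A. The fourth stereocentre is the remote sec-butyl carbon of the acyl chain. The sensitive parts are the allylic C3 ester at the end of the dienone (its C3–H is vinylogously acidic, so equilibrating base can epimerise it), the isopropylidene enone and the dienoate, whose aldehyde precursor racemises easily. The difficulty is to make the quaternary C5 next to the C4 methyl group with cis relative and defined absolute configuration, and then to place the C3 oxygen cis to both. The plan rests on one feature of ring A. A cis C4-methyl/C5 pair on a cyclohexene with a C2=C3 alkene is what (E)-1-methylbutadiene and a 2-substituted acrolein give in an ortho, carbonyl-endo [4+2] addition, provided the C5 methyl is carried as the formyl carbon. Once oxidised to the acid, that carbon can reach C3 only on its own face, so a lactone passes the configuration of C5 on to C3.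

## Retrosynthetic reasoning

The ester C–O bond at C3 is cut first, so that target 34 comes from alcohol 26 and acid 32. The dienoate would not survive the enolate, oxidation and fluoride steps of the core, and acylation at oxygen leaves C3 untouched. Acid 32 goes back through ester 31 to aldehyde 28 and phosphonate 29 (cut at C4=C5 of the chain), and 28 to the chiral-pool alcohol 27, which supplies the side-chain stereocentre.

In 26, handled as its silyl ether 25, the exocyclic C7=C(CH3)2 bond is cut. This leads through aldol 23 to dienone 20 and acetone 21. C7 is the only carbon of 20 that a kinetic base deprotonates, so three carbons arrive in one C–C bond formation. The forward reaction has to dehydrate towards the ring and not towards a methyl group.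

Ring B is opened at C9=C10. Dienone 20 is the dehydration product of ketol 18, and 18 is the intramolecular aldol of diketone 16, in which the side-chain methyl carbon C9 attacks the C10 carbonyl. The chain C6–C9 already hangs on C5, so the ring closure is six-membered and needs no new stereocontrol. The forward reaction must enolise the methyl group without disturbing the γ C3–H of the enone.

The C10 carbonyl of 16 is traced, through ketal 15, to the C10 methylene group of silyl ether 14. C10 enters the synthesis as an unoxidised CH2, and C1=C2 is the only alkene of 14, so allylic oxidation is the direct way to activate it. C3, the other allylic carbon, is already oxygenated and screened by the silyl group.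

The C5 methyl group, the C3 oxygen and C1=C2 are traced back together. Alcohol 13 is the Wolff–Kishner product of lactol 11, which comes from unsaturated lactone 10. Lactone 10 is the dehydroiodination product of iodolactone 9, and 9 arises from acid 8, the oxidation product of aldehyde 7. Cutting the lactone C3–O bond and the C2–I bond returns the C2=C3 alkene of 7. The gain is that the C3 configuration follows from C5 by geometry alone, and that the same carbon serves in turn as formyl, carboxyl and methyl.

Aldehyde 7 is cut at C4–C5 and C1–C10 into dienophile 5 and diene 6. This is the only disconnection that makes the quaternary centre, its cis neighbour and ring A at once, from achiral partners, with the absolute configuration set by a catalyst. The forward reaction needs ortho regiochemistry, carbonyl-endo orientation and one enal face.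

Dienophile 5 is cut at its C5=C10 methylene bond into aldehyde 3 and formaldehyde 4. Aldehyde 3 is the reduction product of ester 2, the ketal of keto ester 1. The precursor is thus three routine steps from a commercial keto ester.

## Alternatives that were turned down

Alternative 1: The C4–CH3 bond (as a C–CH2Si bond) and the C5–C6 bond are cut on a preformed ring A enone. The substrate is (4S)-4-{[(bromomethyl)dimethylsilyl]oxy}-2-methylcyclohex-2-en-1-one A2. In the forward key step a radical chain turns the bromide of A2 into a silylmethyl radical that closes 5-exo onto C4. The tertiary α-keto radical left at C5 is trapped by allyltributylstannane A3 to give the cis-fused oxasilolane ketone A1. In its favour, the C3-oxygen/C4-carbon cis relation is enforced by the five-membered tether, and a radical step tolerates the crowding at the quaternary carbon. On the C3/C4 relation this is as secure as the lactone relay chosen here. Against it, A2 has to be obtained as a single enantiomer beforehand. The C5 configuration depends on A3 approaching anti to the new ring fusion in an intermolecular step. The allyl group brings only three of the four ring B carbons. The C–Si bond has still to become C–H, and C1=C2 must be added by a later dehydrogenation. The chosen route instead sets C4 and C5 in one catalytic step with absolute control and brings C6 to C9 in the dienophile.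

Alternative 2: Both ring alkenes are cut, C9=C10 and C1=C2, which opens the bicycle to the acyclic dienyne A5. In the forward key step the second-generation Grubbs catalyst loads on the pentenyl alkene of A5 and adds to the C10≡C1 alkyne to close ring B. The resulting C1 carbene closes ring A onto the C3 vinyl group, giving the diene silyl ether A4. This closes two rings and delivers the whole C9=C10–C1=C2 diene in one step, without the elimination, allylic oxidation and aldol that the chosen route spends on the same unsaturation. On that point it is the stronger plan. Against it, all three contiguous stereocentres, including a quaternary carbon bearing an ethynyl group, must be built in an open chain with no ring to relay configuration. The catalyst has to start at the correct alkene and engage an alkyne on a quaternary carbon. A4 still lacks the C8 oxygen and the C7 substituent, so a regioselective allylic oxidation beside the oxygenated C3 remains. The chosen route puts the stereochemical problem into a single cycloaddition.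

Alternative 3: Ring B is cut at C5–C6 and C7–C8. The ring A dienyl silyl ether A7 and methyl acrylate A8 combine under heat or Et2AlCl to the bicyclic ester A6, with C9=C10 already in place. It is convergent. Ring B arrives with the C8 oxygen and a C7 carbon substituent that can be turned into the isopropylidene group, so ring B functionality costs fewer steps than in the chosen route. On that point it is stronger. Against it, the quaternary C5 forms at a fully substituted diene terminus, which slows the cycloaddition and strains the s-cis conformer. Facial selectivity at C5 rests only on the neighbouring C4 methyl group. A7 needs a prior enantioselective synthesis of the cis C3/C4 pair. C1=C2 has to be introduced late by dehydrogenation. The chosen route offers catalyst control of the absolute configuration and a geometric, not statistical, link between C5 and C3.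

Key step: step 4

Assumption: the sense of induction in step 4 is taken from the usual pre-transition-state picture of this catalyst class (formyl C–H···O contact, s-trans enal, attack on the face remote from the shielding aryl group), which points to the (R)-catalyst for 7. If the opposite sense were found, the (S)-catalyst would be used with no other change.

## Route

Step 1
Reactants: 1 ethyl 5-oxohexanoate
Product: 2 ethyl 4-(2-methyl-1,3-dioxolan-2-yl)butanoate
Conditions: ethylene glycol, p-toluenesulfonic acid (cat.), toluene, reflux, Dean–Stark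
Reagents that add atoms: ethylene glycol, OCCO
Why: Acid-catalysed ketalisation with azeotropic removal of water; the ketone (future C8) is masked so that the ester can be reduced alone and stays inert until ring B is closed.

Step 2
Reactants: 2 ethyl 4-(2-methyl-1,3-dioxolan-2-yl)butanoate
Product: 3 4-(2-methyl-1,3-dioxolan-2-yl)butanal
Conditions: i-Bu2AlH (1.05 equiv), CH2Cl2, −78 °C; MeOH, then aq. potassium sodium tartrate
Reagents that add atoms: none
Why: Partial reduction of an ester; the aluminium hemiacetal persists at −78 °C and releases the aldehyde only on work-up.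

Step 3
Reactants: 3 4-(2-methyl-1,3-dioxolan-2-yl)butanal; 4 formaldehyde (37% aq.)
Product: 5 2-methylidene-4-(2-methyl-1,3-dioxolan-2-yl)butanal
Conditions: pyrrolidine (10 mol%), propionic acid (10 mol%), i-PrOH, 45 °C
Reagents that add atoms: none
Why: Amine-catalysed α-methylenation (Mannich condensation of the enamine with formaldehyde, then β-elimination of the amine); the weakly acidic buffer spares the ketal. The enal should be kept cold and used promptly.

Step 4
Reactants: 5 2-methylidene-4-(2-methyl-1,3-dioxolan-2-yl)butanal; 6 (E)-penta-1,3-diene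
Product: 7 (1S,2S)-2-methyl-1-[2-(2-methyl-1,3-dioxolan-2-yl)ethyl]cyclohex-3-ene-1-carbaldehyde
Conditions: (R)-3,3-diphenyl-1-(2-methylphenyl)tetrahydro-1H,3H-pyrrolo[1,2-c][1,3,2]oxazaborole (20 mol%), Tf2NH (16 mol%), 6 (3 equiv), CH2Cl2, −78 → −40 °C
Reagents that add atoms: none
Why: Enantioselective Diels–Alder reaction of a 2-substituted acrolein under a chiral oxazaborolidinium Lewis acid, a pairing of catalyst and dienophile class that is established for acyclic 1-substituted butadienes. The aldehyde binds boron anti to the alkene, with a formyl C–H···O contact to the ring oxygen; this locks the s-trans enal over one aryl group of the catalyst and lowers its LUMO, and the diene adds in a concerted, asynchronous [4+2] step in which the C1–C10 bond runs ahead of the C4–C5 bond. Ring A is closed by this intermolecular cycloaddition, both σ bonds forming suprafacially on each partner in one transition state, so no separate ring-closure mode has to be won. Ortho regiochemistry follows from the large HOMO coefficient at the unsubstituted diene terminus meeting the large LUMO coefficient at the enal β-carbon. C5 is set by the catalyst: the aryl group of the (R)-catalyst covers the Si face of the α-carbon and the diene adds to the Re face. C4 is set relative to C5 by the E geometry of 6 together with the formyl-endo orientation, which puts the methyl group cis to the formyl group; an acyclic diene has no bridging methylene to force the α-substituent endo, so the carbonyl-endo transition state should dominate. The quaternary C5 has no α-hydrogen, so the adduct cannot epimerise afterwards.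

Step 5
Reactants: 7 (1S,2S)-2-methyl-1-[2-(2-methyl-1,3-dioxolan-2-yl)ethyl]cyclohex-3-ene-1-carbaldehyde
Product: 8 (1S,2S)-2-methyl-1-[2-(2-methyl-1,3-dioxolan-2-yl)ethyl]cyclohex-3-ene-1-carboxylic acid
Conditions: NaClO2, NaH2PO4, 2-methylbut-2-ene, t-BuOH/H2O, 0 °C → rt
Reagents that add atoms: sodium chlorite, [Na+].[O-]Cl=O
Why: Pinnick oxidation; the scavenger removes hypochlorous acid before it reaches the ring alkene, and the phosphate buffer is mild enough for the ketal.

Step 6
Reactants: 8 (1S,2S)-2-methyl-1-[2-(2-methyl-1,3-dioxolan-2-yl)ethyl]cyclohex-3-ene-1-carboxylic acid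
Product: 9 (1R,4R,5R,8R)-4-iodo-8-methyl-1-[2-(2-methyl-1,3-dioxolan-2-yl)ethyl]-6-oxabicyclo[3.2.1]octan-7-one
Conditions: I2, NaHCO3, THF/H2O, 0 °C → rt, dark
Reagents that add atoms: iodine, II
Why: Iodolactonisation; the iodonium ion forms on the alkene face anti to the carboxylate, which then attacks C3 in the 5-exo mode normal for cyclohex-3-ene carboxylic acids, with trans-diaxial opening. The carboxyl group can bridge only on its own face, so the C3 oxygen is fixed cis to the C5 carbon and the C4 methyl group, and iodine goes to C2 trans to oxygen.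

Step 7
Reactants: 9 (1R,4R,5R,8R)-4-iodo-8-methyl-1-[2-(2-methyl-1,3-dioxolan-2-yl)ethyl]-6-oxabicyclo[3.2.1]octan-7-one
Product: 10 (1R,5S,8R)-8-methyl-1-[2-(2-methyl-1,3-dioxolan-2-yl)ethyl]-6-oxabicyclo[3.2.1]oct-3-en-7-one
Conditions: 1,8-diazabicyclo[5.4.0]undec-7-ene (DBU), toluene, 100 °C
Reagents that add atoms: none
Why: E2 dehydroiodination; the axial C2 iodide has an antiperiplanar hydrogen only at C1, because C3 is a bridgehead, so the alkene can form only as C1=C2.

Step 8
Reactants: 10 (1R,5S,8R)-8-methyl-1-[2-(2-methyl-1,3-dioxolan-2-yl)ethyl]-6-oxabicyclo[3.2.1]oct-3-en-7-one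
Product: 11 (1R,5S,8R)-8-methyl-1-[2-(2-methyl-1,3-dioxolan-2-yl)ethyl]-6-oxabicyclo[3.2.1]oct-3-en-7-ol (both C7 epimers)
Conditions: i-Bu2AlH (1.1 equiv), CH2Cl2, −78 °C; MeOH, then aq. potassium sodium tartrate
Reagents that add atoms: none
Why: Partial reduction of a lactone to the lactol, stopped at the aluminium lactolate at −78 °C.

Step 9
Reactants: 11 (1R,5S,8R)-8-methyl-1-[2-(2-methyl-1,3-dioxolan-2-yl)ethyl]-6-oxabicyclo[3.2.1]oct-3-en-7-ol
Product: 13 (1S,5S,6R)-5,6-dimethyl-5-[2-(2-methyl-1,3-dioxolan-2-yl)ethyl]cyclohex-2-en-1-ol, via hydrazone 12 (not isolated)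
Conditions: N2H4·H2O, diethylene glycol, 130 °C; then KOH, 195 °C, argon
Reagents that add atoms: none
Why: Wolff–Kishner reduction (Huang-Minlon procedure) of the hydroxy aldehyde that is in equilibrium with the lactol: the open form gives hydrazone 12, which loses N2 under KOH, so the former formyl carbon becomes the C5 methyl group and C3 is released as the free alcohol. No stereocentre is touched and the ketal is stable to base.

Step 10
Reactants: 13 (1S,5S,6R)-5,6-dimethyl-5-[2-(2-methyl-1,3-dioxolan-2-yl)ethyl]cyclohex-2-en-1-ol
Product: 14 tert-butyl({(1S,5S,6R)-5,6-dimethyl-5-[2-(2-methyl-1,3-dioxolan-2-yl)ethyl]cyclohex-2-en-1-yl}oxy)dimethylsilane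
Conditions: TBSCl, imidazole, DMF, rt → 40 °C
Reagents that add atoms: tert-butyldimethylsilyl chloride, CC(C)(C)[Si](C)(C)Cl
Why: Silylation of the secondary alcohol; the ether keeps the allylic alcohol from being oxidised in step 11 and from reacting with the amide bases of steps 13 and 15.

Step 11
Reactants: 14 tert-butyl({(1S,5S,6R)-5,6-dimethyl-5-[2-(2-methyl-1,3-dioxolan-2-yl)ethyl]cyclohex-2-en-1-yl}oxy)dimethylsilane
Product: 15 (4S,5R,6R)-4-[(tert-butyldimethylsilyl)oxy]-5,6-dimethyl-6-[2-(2-methyl-1,3-dioxolan-2-yl)ethyl]cyclohex-2-en-1-one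
Conditions: CrO3, 3,5-dimethylpyrazole, CH2Cl2, −20 °C
Reagents that add atoms: chromium trioxide, O=[Cr](=O)=O
Why: Allylic oxidation of a cyclohexene to the cyclohexenone by the hexavalent chromium–pyrazole complex; C10 is the only allylic methylene, while C3–H is tertiary, screened by the silyl group and inductively deactivated. 3-Silyloxycyclohexenes are a known substrate class for conversion into 4-silyloxycyclohex-2-enones in this way.

Step 12
Reactants: 15 (4S,5R,6R)-4-[(tert-butyldimethylsilyl)oxy]-5,6-dimethyl-6-[2-(2-methyl-1,3-dioxolan-2-yl)ethyl]cyclohex-2-en-1-one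
Product: 16 (4S,5R,6R)-4-[(tert-butyldimethylsilyl)oxy]-5,6-dimethyl-6-(3-oxobutyl)cyclohex-2-en-1-one
Conditions: pyridinium p-toluenesulfonate, acetone/H2O, 50 °C
Reagents that add atoms: water, O
Why: Mild acid-catalysed ketal hydrolysis; the weak acid should leave the secondary silyl ether and the γ-silyloxy enone intact.

Step 13
Reactants: 16 (4S,5R,6R)-4-[(tert-butyldimethylsilyl)oxy]-5,6-dimethyl-6-(3-oxobutyl)cyclohex-2-en-1-one
Product: 18 (4aR,5R,6S)-6-[(tert-butyldimethylsilyl)oxy]-8a-hydroxy-4a,5-dimethyl-3,4,4a,5,6,8a-hexahydronaphthalen-2(1H)-one (C8a epimers), via lithium enolate 17 (not isolated)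
Conditions: LiN(i-Pr)2 (1.05 equiv), THF, −78 → −40 °C; AcOH, −78 °C
Reagents that add atoms: none
Why: Kinetic deprotonation of the methyl ketone at its methyl group (the enone has no α′-hydrogen and its γ C3–H is not removed at −78 °C), then intramolecular aldol addition of the enolate to the C10 carbonyl through a six-membered chair transition state. The new carbinol centre at C10 is lost in step 14, so its configuration does not matter.

Step 14
Reactants: 18 (4aR,5R,6S)-6-[(tert-butyldimethylsilyl)oxy]-8a-hydroxy-4a,5-dimethyl-3,4,4a,5,6,8a-hexahydronaphthalen-2(1H)-one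
Product: 20 (4aR,5R,6S)-6-[(tert-butyldimethylsilyl)oxy]-4a,5-dimethyl-4,4a,5,6-tetrahydronaphthalen-2(3H)-one, via tertiary mesylate 19 (not isolated)
Conditions: MsCl, Et3N, CH2Cl2, 0 °C → rt
Reagents that add atoms: none
Why: Sulfene-type mesylation of the tertiary alcohol and E1cB elimination through the C8 enolate; only C9 carries β-hydrogens, so the alkene is C9=C10, and the linear dienone forms without an equilibrating base that could reopen the aldol or epimerise C3.

Step 15
Reactants: 20 (4aR,5R,6S)-6-[(tert-butyldimethylsilyl)oxy]-4a,5-dimethyl-4,4a,5,6-tetrahydronaphthalen-2(3H)-one; 21 acetone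
Product: 23 (4aR,5R,6S)-6-[(tert-butyldimethylsilyl)oxy]-3-(2-hydroxypropan-2-yl)-4a,5-dimethyl-4,4a,5,6-tetrahydronaphthalen-2(3H)-one (C3 epimers), via lithium dienolate 22 (not isolated)
Conditions: LiN(i-Pr)2 (1.1 equiv), THF, −78 °C; then 21, −78 °C; AcOH, −78 °C
Reagents that add atoms: none
Why: Kinetic α′-deprotonation of the dienone at C7 gives the cross-conjugated enolate, which adds to acetone (aldol addition). The cold quench prevents retro-aldol, and the new C7 centre is removed in step 16.

Step 16
Reactants: 23 (4aR,5R,6S)-6-[(tert-butyldimethylsilyl)oxy]-3-(2-hydroxypropan-2-yl)-4a,5-dimethyl-4,4a,5,6-tetrahydronaphthalen-2(3H)-one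
Product: 25 (4aR,5R,6S)-6-[(tert-butyldimethylsilyl)oxy]-4a,5-dimethyl-3-(propan-2-ylidene)-4,4a,5,6-tetrahydronaphthalen-2(3H)-one, via tertiary mesylate 24 (not isolated)
Conditions: MsCl, Et3N, CH2Cl2, 0 °C; then DBU, rt
Reagents that add atoms: none
Why: Mesylation of the tertiary alcohol and E1cB elimination with loss of the acidic C7 hydrogen, which gives the conjugated tetrasubstituted isopropylidene alkene and not the isopropenyl isomer.

Step 17
Reactants: 25 (4aR,5R,6S)-6-[(tert-butyldimethylsilyl)oxy]-4a,5-dimethyl-3-(propan-2-ylidene)-4,4a,5,6-tetrahydronaphthalen-2(3H)-one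
Product: 26 (4aR,5R,6S)-6-hydroxy-4a,5-dimethyl-3-(propan-2-ylidene)-4,4a,5,6-tetrahydronaphthalen-2(3H)-one
Conditions: HF·pyridine, THF, 0 °C → rt
Reagents that add atoms: none
Why: Fluoride cleavage of the Si–O bond under mildly acidic conditions, preferred to basic fluoride so that the vinylogously acidic C3–H is left alone.

Step 18
Reactants: 27 (S)-2-methylbutan-1-ol
Product: 28 (S)-2-methylbutanal
Conditions: 2,2,6,6-tetramethylpiperidin-1-oxyl (cat.), KBr (cat.), NaOCl, NaHCO3, CH2Cl2/H2O, 0 °C; dried CH2Cl2 solution used at once
Reagents that add atoms: none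
Why: Nitroxyl-catalysed hypochlorite oxidation of a primary alcohol (Anelli conditions); the buffered two-phase medium at 0 °C and immediate use of the solution should keep the α-stereocentre of the volatile aldehyde intact.

Step 19
Reactants: 28 (S)-2-methylbutanal; 29 ethyl (E)-4-(diethoxyphosphoryl)but-2-enoate
Product: 31 ethyl (2E,4E,6S)-6-methylocta-2,4-dienoate, via lithiated phosphonate 30 (not isolated)
Conditions: 29, LiN(SiMe3)2, THF, −78 °C; then 28, −78 → 0 °C
Reagents that add atoms: none
Why: Horner–Wadsworth–Emmons olefination with the vinylogous phosphonate; the stabilised anion gives the (E)-alkene at C4=C5 and the 2E geometry is already present in 29. Adding the aldehyde to the preformed anion leaves no free base to racemise C6.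

Step 20
Reactants: 31 ethyl (2E,4E,6S)-6-methylocta-2,4-dienoate
Product: 32 (2E,4E,6S)-6-methylocta-2,4-dienoic acid
Conditions: LiOH, THF/MeOH/H2O, rt; then aq. HCl
Reagents that add atoms: lithium hydroxide, [Li+].[OH-]
Why: Ester saponification by acyl–oxygen cleavage; the diene geometry and the remote stereocentre are not affected at room temperature.

Step 21
Reactants: 26 (4aR,5R,6S)-6-hydroxy-4a,5-dimethyl-3-(propan-2-ylidene)-4,4a,5,6-tetrahydronaphthalen-2(3H)-one; 32 (2E,4E,6S)-6-methylocta-2,4-dienoic acid
Product: 34 (1R,2S,8aR)-1,8a-dimethyl-6-oxo-7-(propan-2-ylidene)-1,2,6,7,8,8a-hexahydronaphthalen-2-yl (2E,4E,6S)-6-methylocta-2,4-dienoate (CNP0215744.1), via mixed anhydride 33 (not isolated)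
Conditions: 32, 2,4,6-trichlorobenzoyl chloride, Et3N, THF, rt; then 26, 4-(dimethylamino)pyridine, toluene, rt
Reagents that add atoms: none
Why: Yamaguchi esterification; the aminopyridine attacks the mixed anhydride at the dienoyl carbonyl and the acylpyridinium ion acylates the C3 hydroxyl. The C3–O bond is not broken, so the configuration at C3 is retained.

## Compound list

1 | ethyl 5-oxohexanoate | CCOC(=O)CCCC(C)=O | starting material
2 | ethyl 4-(2-methyl-1,3-dioxolan-2-yl)butanoate | CCOC(=O)CCCC1(C)OCCO1 | intermediate
3 | 4-(2-methyl-1,3-dioxolan-2-yl)butanal | O=CCCCC1(C)OCCO1 | intermediate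
4 | formaldehyde | C=O | starting material
5 | 2-methylidene-4-(2-methyl-1,3-dioxolan-2-yl)butanal | C=C(C=O)CCC1(C)OCCO1 | intermediate
6 | (E)-penta-1,3-diene | C/C=C/C=C | starting material
7 | (1S,2S)-2-methyl-1-[2-(2-methyl-1,3-dioxolan-2-yl)ethyl]cyclohex-3-ene-1-carbaldehyde (methyl cis to formyl) | O=C[C@]1(CCC2(C)OCCO2)CCC=C[C@@H]1C | intermediate
8 | (1S,2S)-2-methyl-1-[2-(2-methyl-1,3-dioxolan-2-yl)ethyl]cyclohex-3-ene-1-carboxylic acid | OC(=O)[C@]1(CCC2(C)OCCO2)CCC=C[C@@H]1C | intermediate
9 | (1R,4R,5R,8R)-4-iodo-8-methyl-1-[2-(2-methyl-1,3-dioxolan-2-yl)ethyl]-6-oxabicyclo[3.2.1]octan-7-one (iodine trans to the lactone oxygen, methyl syn to the lactone bridge) | C[C@H]1[C@H]2OC(=O)[C@]1(CCC3(C)OCCO3)CC[C@H]2I | intermediate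
10 | (1R,5S,8R)-8-methyl-1-[2-(2-methyl-1,3-dioxolan-2-yl)ethyl]-6-oxabicyclo[3.2.1]oct-3-en-7-one | C[C@H]1[C@H]2OC(=O)[C@]1(CCC3(C)OCCO3)CC=C2 | intermediate
11 | (1R,5S,8R)-8-methyl-1-[2-(2-methyl-1,3-dioxolan-2-yl)ethyl]-6-oxabicyclo[3.2.1]oct-3-en-7-ol (both C7 epimers) | C[C@H]1[C@H]2OC(O)[C@]1(CCC3(C)OCCO3)CC=C2 | intermediate
12 | (1S,5R,6R)-5-(hydrazinylidenemethyl)-6-methyl-5-[2-(2-methyl-1,3-dioxolan-2-yl)ethyl]cyclohex-2-en-1-ol (hydrazone of the ring-opened form of 11) | C[C@H]1[C@@H](O)C=CC[C@]1(C=NN)CCC2(C)OCCO2 | intermediate (not isolated)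
13 | (1S,5S,6R)-5,6-dimethyl-5-[2-(2-methyl-1,3-dioxolan-2-yl)ethyl]cyclohex-2-en-1-ol | C[C@H]1[C@@H](O)C=CC[C@]1(C)CCC2(C)OCCO2 | intermediate
14 | tert-butyl({(1S,5S,6R)-5,6-dimethyl-5-[2-(2-methyl-1,3-dioxolan-2-yl)ethyl]cyclohex-2-en-1-yl}oxy)dimethylsilane | C[C@H]1[C@@H](O[Si](C)(C)C(C)(C)C)C=CC[C@]1(C)CCC2(C)OCCO2 | intermediate
15 | (4S,5R,6R)-4-[(tert-butyldimethylsilyl)oxy]-5,6-dimethyl-6-[2-(2-methyl-1,3-dioxolan-2-yl)ethyl]cyclohex-2-en-1-one | C[C@H]1[C@@H](O[Si](C)(C)C(C)(C)C)C=CC(=O)[C@]1(C)CCC2(C)OCCO2 | intermediate
16 | (4S,5R,6R)-4-[(tert-butyldimethylsilyl)oxy]-5,6-dimethyl-6-(3-oxobutyl)cyclohex-2-en-1-one | C[C@H]1[C@@H](O[Si](C)(C)C(C)(C)C)C=CC(=O)[C@]1(C)CCC(C)=O | intermediate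
17 | lithium enolate of 16, deprotonated at the side-chain methyl group | [Li+].C[C@H]1[C@@H](O[Si](C)(C)C(C)(C)C)C=CC(=O)[C@]1(C)CCC([O-])=C | intermediate (not isolated)
18 | (4aR,5R,6S)-6-[(tert-butyldimethylsilyl)oxy]-8a-hydroxy-4a,5-dimethyl-3,4,4a,5,6,8a-hexahydronaphthalen-2(1H)-one (C8a epimers) | C[C@H]1[C@@H](O[Si](C)(C)C(C)(C)C)C=CC2(O)CC(=O)CC[C@]12C | intermediate
19 | methanesulfonate of 18 at the C8a hydroxyl | C[C@H]1[C@@H](O[Si](C)(C)C(C)(C)C)C=CC2(OS(C)(=O)=O)CC(=O)CC[C@]12C | intermediate (not isolated)
20 | (4aR,5R,6S)-6-[(tert-butyldimethylsilyl)oxy]-4a,5-dimethyl-4,4a,5,6-tetrahydronaphthalen-2(3H)-one | C[C@H]1[C@@H](O[Si](C)(C)C(C)(C)C)C=CC2=CC(=O)CC[C@]12C | intermediate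
21 | acetone | CC(C)=O | starting material
22 | lithium enolate of 20, deprotonated at C3 of the naphthalenone (C7 of the target) | [Li+].C[C@H]1[C@@H](O[Si](C)(C)C(C)(C)C)C=CC2=CC([O-])=CC[C@]12C | intermediate (not isolated)
23 | (4aR,5R,6S)-6-[(tert-butyldimethylsilyl)oxy]-3-(2-hydroxypropan-2-yl)-4a,5-dimethyl-4,4a,5,6-tetrahydronaphthalen-2(3H)-one (C3 epimers) | C[C@H]1[C@@H](O[Si](C)(C)C(C)(C)C)C=CC2=CC(=O)C(C(C)(C)O)C[C@]12C | intermediate
24 | methanesulfonate of 23 at the tertiary hydroxyl | C[C@H]1[C@@H](O[Si](C)(C)C(C)(C)C)C=CC2=CC(=O)C(C(C)(C)OS(C)(=O)=O)C[C@]12C | intermediate (not isolated)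
25 | (4aR,5R,6S)-6-[(tert-butyldimethylsilyl)oxy]-4a,5-dimethyl-3-(propan-2-ylidene)-4,4a,5,6-tetrahydronaphthalen-2(3H)-one | C[C@H]1[C@@H](O[Si](C)(C)C(C)(C)C)C=CC2=CC(=O)C(=C(C)C)C[C@]12C | intermediate
26 | (4aR,5R,6S)-6-hydroxy-4a,5-dimethyl-3-(propan-2-ylidene)-4,4a,5,6-tetrahydronaphthalen-2(3H)-one | C[C@H]1[C@@H](O)C=CC2=CC(=O)C(=C(C)C)C[C@]12C | intermediate
27 | (S)-2-methylbutan-1-ol | CC[C@H](C)CO | starting material
28 | (S)-2-methylbutanal | CC[C@H](C)C=O | intermediate
29 | ethyl (E)-4-(diethoxyphosphoryl)but-2-enoate | CCOC(=O)/C=C/CP(=O)(OCC)OCC | starting material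
30 | lithium salt of 29, anion at the carbon next to phosphorus | [Li+].CCOC(=O)/C=C/[CH-]P(=O)(OCC)OCC | intermediate (not isolated)
31 | ethyl (2E,4E,6S)-6-methylocta-2,4-dienoate | CC[C@H](C)/C=C/C=C/C(=O)OCC | intermediate
32 | (2E,4E,6S)-6-methylocta-2,4-dienoic acid | CC[C@H](C)/C=C/C=C/C(=O)O | intermediate
33 | (2E,4E,6S)-6-methylocta-2,4-dienoic 2,4,6-trichlorobenzoic anhydride | CC[C@H](C)/C=C/C=C/C(=O)OC(=O)c1c(Cl)cc(Cl)cc1Cl | intermediate (not isolated)
34 | (1R,2S,8aR)-1,8a-dimethyl-6-oxo-7-(propan-2-ylidene)-1,2,6,7,8,8a-hexahydronaphthalen-2-yl (2E,4E,6S)-6-methylocta-2,4-dienoate | CC[C@H](C)/C=C/C=C/C(=O)O[C@H]1C=CC2=CC(=O)C(=C(C)C)C[C@]2(C)[C@H]1C | target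

## Step count and least certain steps

Total step count: 21. Longest linear sequence: 18 steps (steps 1 to 17, then step 21), from ethyl 5-oxohexanoate; steps 18 to 20 form the three-step side-chain branch.

Step 4 (key step). Three things may go wrong. The cationic boron catalyst may be tied up or consumed by the ketal oxygens, so that turnover stops. The carbonyl-endo preference may erode, because the α-substituent competes with the formyl group for the endo position, and this would give the trans C4/C5 isomer. The enal face may be discriminated less cleanly than needed. Fallback: from 5 and 6, a Me2AlCl-promoted cycloaddition at −78 °C in CH2Cl2 should give the racemic cis aldehyde F1. Pinnick oxidation as in step 5 would give the racemic acid F2, which would be resolved by crystallisation of its 1-phenylethylammonium salt F3 (one amine enantiomer is used, chosen so that the salt of the 1S,2S acid crystallises). Acidification returns the route to 8.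

Step 9. Hydrazone formation may be incomplete, because the aldehyde is neopentylic and held as the lactol. At 195 °C in strong base the allylic alkoxide may isomerise, and diimide from adventitious oxidation of hydrazine may reduce C1=C2. Fallback: from 10, LiAlH4 in THF should give the diol F4. The primary hydroxyl would be sulfonylated selectively (TsCl, pyridine, 0 °C) to the tosylate F5, and the secondary hydroxyl silylated at once (TBSCl, imidazole, DMF) to the silyl ether tosylate F6, before the free hydroxyl can displace the tosylate. Hydride displacement with LiBHEt3 in refluxing THF would then give the methyl group and return the route to 14.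

Step 11. Oxygen may be delivered to the other end of the allylic system (C2), which would give the transposed enone. Hydrogen abstraction at C3 would destroy that stereocentre, and the hindered, neopentylic C10 may react slowly enough for over-oxidation to compete. Fallback: from 14, SeO2 (cat.) with t-BuOOH in CH2Cl2 would oxidise by an ene reaction and [2,3]-shift, a sequence that leaves oxygen on the carbon that lost hydrogen, to give the allylic alcohol F7. Dess–Martin periodinane would then give the enone and return the route to 15.

Step 13. Proton transfer within the enolate, to the C7 side of the ketone or to the γ position of the enone, may outrun ring closure. Retro-aldol on warming would also expose C3 to epimerisation. Fallback: from 16, enamine catalysis with pyrrolidine and acetic acid in toluene at 60 °C (the second stage of a Robinson annulation) would activate only the unhindered methyl ketone in a buffered medium and condense directly to 20. Step 14 is then skipped and no new compound arises, F0.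

Step 21. Acylation of the hindered allylic alcohol next to the C4 methyl group may be slow. The activated dienoate could then isomerise through a vinylketene, or the alcohol could eliminate. Fallback: from 26, coupling with diethylphosphonoacetic acid and dicyclohexylcarbodiimide, which tolerates hindered alcohols, would give the phosphonoacetate F9. Separately, 28 and (triphenylphosphoranylidene)acetaldehyde would give (S,E)-4-methylhex-2-enal F8. A Horner–Wadsworth–Emmons reaction of F9 with F8 under LiCl and DBU in MeCN would build the (2E,4E)-dienoate on the ester oxygen and arrive at 34.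

## Further compounds

F1 | step 4 | racemic cis-2-methyl-1-[2-(2-methyl-1,3-dioxolan-2-yl)ethyl]cyclohex-3-ene-1-carbaldehyde (7 and its enantiomer) | O=C[C@]1(CCC2(C)OCCO2)CCC=C[C@@H]1C.O=C[C@@]1(CCC2(C)OCCO2)CCC=C[C@H]1C
F2 | step 4 | racemic cis-2-methyl-1-[2-(2-methyl-1,3-dioxolan-2-yl)ethyl]cyclohex-3-ene-1-carboxylic acid (8 and its enantiomer) | OC(=O)[C@]1(CCC2(C)OCCO2)CCC=C[C@@H]1C.OC(=O)[C@@]1(CCC2(C)OCCO2)CCC=C[C@H]1C
F3 | step 4 | 1-phenylethylammonium (1S,2S)-2-methyl-1-[2-(2-methyl-1,3-dioxolan-2-yl)ethyl]cyclohex-3-ene-1-carboxylate (cation drawn without its configuration) | [O-]C(=O)[C@]1(CCC2(C)OCCO2)CCC=C[C@@H]1C.CC([NH3+])c1ccccc1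
F4 | step 9 | (1S,5R,6R)-5-(hydroxymethyl)-6-methyl-5-[2-(2-methyl-1,3-dioxolan-2-yl)ethyl]cyclohex-2-en-1-ol | C[C@H]1[C@@H](O)C=CC[C@]1(CO)CCC2(C)OCCO2
F5 | step 9 | {(1R,5S,6R)-5-hydroxy-6-methyl-1-[2-(2-methyl-1,3-dioxolan-2-yl)ethyl]cyclohex-3-en-1-yl}methyl 4-methylbenzenesulfonate | C[C@H]1[C@@H](O)C=CC[C@]1(COS(=O)(=O)c2ccc(C)cc2)CCC3(C)OCCO3
F6 | step 9 | {(1R,5S,6R)-5-[(tert-butyldimethylsilyl)oxy]-6-methyl-1-[2-(2-methyl-1,3-dioxolan-2-yl)ethyl]cyclohex-3-en-1-yl}methyl 4-methylbenzenesulfonate | C[C@H]1[C@@H](O[Si](C)(C)C(C)(C)C)C=CC[C@]1(COS(=O)(=O)c2ccc(C)cc2)CCC3(C)OCCO3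
F7 | step 11 | (4S,5R,6R)-4-[(tert-butyldimethylsilyl)oxy]-5,6-dimethyl-6-[2-(2-methyl-1,3-dioxolan-2-yl)ethyl]cyclohex-2-en-1-ol (C1 epimers) | C[C@H]1[C@@H](O[Si](C)(C)C(C)(C)C)C=CC(O)[C@]1(C)CCC2(C)OCCO2
F0 | step 13 | none | none
F8 | step 21 | (S,E)-4-methylhex-2-enal | CC[C@H](C)/C=C/C=O
F9 | step 21 | (1R,2S,8aR)-1,8a-dimethyl-6-oxo-7-(propan-2-ylidene)-1,2,6,7,8,8a-hexahydronaphthalen-2-yl 2-(diethoxyphosphoryl)acetate | CCOP(=O)(CC(=O)O[C@H]1C=CC2=CC(=O)C(=C(C)C)C[C@]2(C)[C@H]1C)OCC
A1 | alternative 1 | cis-fused 2,8,8-trimethyl-2-(prop-2-en-1-yl)-7-oxa-8-silabicyclo[4.3.0]nonan-3-one (oxasilolane ketone with the C5 methyl and allyl groups) | C[Si]1(C)C[C@H]2[C@H](CCC(=O)[C@]2(C)CC=C)O1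
A2 | alternative 1 | (4S)-4-{[(bromomethyl)dimethylsilyl]oxy}-2-methylcyclohex-2-en-1-one | CC1=C[C@@H](O[Si](C)(C)CBr)CCC1=O
A3 | alternative 1 | allyltributylstannane | C=CC[Sn](CCCC)(CCCC)CCCC
A4 | alternative 2 | tert-butyl{[(1R,2S,8aR)-1,8a-dimethyl-1,2,6,7,8,8a-hexahydronaphthalen-2-yl]oxy}dimethylsilane | CC(C)(C)[Si](C)(C)O[C@H]1C=CC2=CCCC[C@]2(C)[C@H]1C
A5 | alternative 2 | tert-butyl{[(3S,4R,5R)-5-ethynyl-4,5-dimethyldeca-1,9-dien-3-yl]oxy}dimethylsilane | C=C[C@H](O[Si](C)(C)C(C)(C)C)[C@H](C)[C@](C)(C#C)CCCC=C
A6 | alternative 3 | methyl 3,7-bis[(tert-butyldimethylsilyl)oxy]-8,8a-dimethyl-1,2,3,5,6,7,8,8a-octahydronaphthalene-2-carboxylate (configuration as in the SMILES) | COC(=O)[C@@H]1C[C@]2(C)[C@@H](C)[C@@H](O[Si](C)(C)C(C)(C)C)CCC2=C[C@@H]1O[Si](C)(C)C(C)(C)C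
A7 | alternative 3 | tert-butyl({(1S,2R)-4-[(E)-2-{[tert-butyl(dimethyl)silyl]oxy}ethenyl]-2,3-dimethylcyclohex-3-en-1-yl}oxy)dimethylsilane | C[C@H]1[C@@H](O[Si](C)(C)C(C)(C)C)CCC(/C=C/O[Si](C)(C)C(C)(C)C)=C1C
A8 | alternative 3 | methyl acrylate | C=CC(=O)OC
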